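The target in this stirred flask grows as the starting material falls, so we can follow the flask by asking what happens to one molecule of starting material. The midnight run is this same flask, followed so far.

- midnight: starting material 22 mM; second substrate 26.4 mM (fed, over 20 min); free enzyme 2.2 µM; the very flask that is asked about, followed so far
- flask: starting material 22 mM; second substrate 26.4 mM (fed, over 20 min); free enzyme 2.2 µM; time 4.0 h

midnight run (percent of the starting material charged)

| time / min | target / % | starting material / % |
|---|---|---|
| 8.00 | 2.9 | 96.9 |
| 12.0 | 6.2 | 93.6 |
| 20.0 | 10.1 | 89.2 |
| 40.0 | 19.3 | 80.6 |
| 60.0 | 26.7 | 73.4 |
| 90.0 | 34.2 | 66.4 |

(each reading ± 0.5 percentage points)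



- amount of target in the flask at 4.0 h, in percent of the starting material charged
- amount of starting material in the flask at 4.0 h, in percent of the starting material charged
- concentration of first product at 4.0 h, in mM

Between the last two readings, [starting material] falls from 73.4% to 66.4% in 30.0 min, which gives 0.00334 /min. This is the turning chance: the chance per minute that one molecule of starting material reacts, taken as the logarithm of the ratio of two readings over the time between them. The bench rule holds it constant, as for a decay (pseudo-first-order), with a half-life of 208 min. From the last reading, our reckoning then leaves 40.2% starting material at 4.0 h, so 59.8% target and, at one first product per target, 13.1 mM of first product.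

But the bench rule counts on a partner in large excess, and the charge ratio of second substrate to starting material is 1.20. Counting one second substrate per target, we reckon the unused part at 18.9 mM at the last reading and 13.3 mM at our estimate, a ratio of 0.702. The readings also give a larger chance, as read, just after the feed, 0.00507 /min. We therefore stand past the rule's border, yet we commit to our figure, with the risk towards more starting material left.

The forecast says 48% target, 52% starting material and 10.6 mM of first product, on this ground: “An equilibrium near 50% conversion (K≈0.7) fits with constant k”. That is a higher figure for starting material than ours.

The flask gives 60.8% target, 39.2% starting material and 13.4 mM of first product.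

    second complex → free enzyme + target (k = 5070 /min)
    starting material + free enzyme ⇌ first complex (K = 16.0 /M, k = 12000 /M/s)
    first complex → loaded enzyme + first product (k = 229 /min)
    second substrate + loaded enzyme ⇌ second complex (K = 27.0 /M, k = 21300 /M/s)
    second substrate ⇌ dormant form (K = 19.6, k = 0.0790 /min)

In the flask, from the last reading to 4.0 h, the turning chance averaged 0.00351 /min, against the 0.00334 /min we read. In the flask at 4.00 h, free second substrate stands at 0.95% of its charge beside 12.8 mM of dormant form, and, counting each forward step alone, loaded enzyme takes it 17 times as fast as it turns dormant. In the neighbour flask with 5.5 × 10⁻⁴ mM of free enzyme, a quarter of the charge in the first flask, scaling the turning chance with the enzyme gives 8.35 × 10⁻⁴ /min, and our reckoning from that leaves 81.8% starting material at 4.0 h. That neighbour flask computes to 76.5% starting material and 23.5% target.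

(The data are calculated with constants of no real substance; the scatter is artificial.)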